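**Retrosynthetic overview**

1. Target 21 ← desilylation of 20 ← C7–C8 bond made by adding a ring-A C10 vinyllithium to the C30 polyenal 17, then acid retro-dehydration (OH leaves C8, H leaves C4'), which shifts every chain double bond by one position and creates the ring-B 4',5'-ene/6',7'-ylidene pattern.
2. 17 ← Wittig union (C7'=C8') of a ring-B C10 phosphonium salt, made from (4R,6R)-4-hydroxy-2,2,6-trimethylcyclohexanone (source of the only stereocentre), with C20 crocetin dialdehyde.
3. Ring-A vinyllithium ← vinyl iodide 7 ← alkenylboronate 6 ← 6-methyl-2-pyrone + allenylboronate 3 by [4+2] cycloaddition and CO2 extrusion.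
4. Enabling feature: ring A is a cyclohexa-1,3-diene (C2=C3–C4=C5) whose two remaining ring atoms are a quaternary CMe2 carbon (C1) and an sp2 carbon (C6) carrying the exocyclic C6=C7 alkene. This is the retron of a 2-pyrone adding across the Me2C=C bond of an allene with loss of CO2, and the quaternary C1 makes aromatisation impossible.
5. Ring order: ring A is the only ring built (step 2); ring B is bought as the cyclohexanone and only re-functionalised.

Key step: step 2

Assumption: 6-methyl-2H-pyran-2-one, (4R,6R)-4-hydroxy-2,2,6-trimethylcyclohexanone and crocetin dialdehyde are taken as purchasable. Locants follow carotenoid numbering, with ring A (cyclohexadienylidene end) unprimed and ring B (hydroxylated end) primed.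

**Route**

Step 1
Reactants: 1 3-methylbuta-1,2-diene
Product: 3 4,4,5,5-tetramethyl-2-(3-methylbuta-1,2-dien-1-yl)-1,3,2-dioxaborolane, via (3-methylbuta-1,2-dien-1-yl)lithium 2 (not isolated)
Conditions: n-BuLi, THF, −78 to −40 °C; i-PrOBpin, −78 °C to rt; HCl in Et2O, 0 °C
Reagents that add atoms: 2-isopropoxy-4,4,5,5-tetramethyl-1,3,2-dioxaborolane, CC(C)OB1OC(C)(C)C(C)(C)O1
Why: Lithiation of a 1,1-dialkylallene at its allenic CH2 terminus followed by borylation (organolithium–borate exchange); the tertiary propargylic position is too hindered for the borate, so boron should end on the CH terminus and give the allenyl rather than the propargyl boronate.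

Step 2
Reactants: 3 4,4,5,5-tetramethyl-2-(3-methylbuta-1,2-dien-1-yl)-1,3,2-dioxaborolane; 4 6-methyl-2H-pyran-2-one
Product: 6 4,4,5,5-tetramethyl-2-[(Z)-(2,6,6-trimethylcyclohexa-2,4-dien-1-ylidene)methyl]-1,3,2-dioxaborolane, via bridged lactone 5 (not isolated)
Conditions: 4 (2 equiv), mesitylene (1 M), BHT (5 mol %), 150 °C, sealed tube, 24–48 h
Reagents that add atoms: none
Why: Proposed new method: a thermal [4+2] cycloaddition of the 2-pyrone diene (termini C3 and C6) with the dimethyl-substituted π bond of allenylboronate 3 should give bridged lactone 5, which loses CO2 by retro-[4+2] at this temperature to unveil the ring-A cyclohexa-1,3-diene; the closest known reaction type is the cycloaddition/CO2 extrusion of 2-pyrones with alkenes and with alkynylboronates, extended here to an allene as the 2π partner. Ring A is closed by this intermolecular [4+2] (one bond from pyrone C3 to the CMe2 carbon, one from the methyl-bearing pyrone C6 to the central allene carbon), the lactone bridge of 5 being only transient, and the quaternary CMe2 carbon prevents aromatisation so the diene survives. The step needs site selectivity between the two allene π bonds: the boron-bearing π bond is conjugated with the empty boron p orbital (poor match for the electrophilic pyrone) and is screened on both faces by the allene methyl groups, whereas the Me2C=C bond is the electron-richer one and is raised further by hyperconjugation with the coplanar C–B bond. Regiochemistry should follow from sterics and polarity together, since the CMe2 terminus avoids the fully substituted, methyl-bearing pyrone C6 and the nucleophilic central allene carbon pairs with that electrophilic terminus. No stereocentre survives (both bridgeheads of racemic 5 become sp2), and the only stereo-element, the exocyclic alkene, is set because the diene must approach the reacting π bond on the face anti to the Bpin group, which places boron cis to the CMe2 carbon (Z), also the thermodynamically preferred geometry of retro-carotenoid end groups.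

Step 3
Reactants: 6 4,4,5,5-tetramethyl-2-[(Z)-(2,6,6-trimethylcyclohexa-2,4-dien-1-ylidene)methyl]-1,3,2-dioxaborolane
Product: 7 (6Z)-6-(iodomethylidene)-1,5,5-trimethylcyclohexa-1,3-diene
Conditions: aq. NaOH (3 M), I2 (1.05 equiv), THF, 0 °C, dark; Na2S2O3 work-up; used at once
Reagents that add atoms: iodine, II
Why: Base-promoted iododeboronation of an alkenyl pinacol boronate (ipso substitution of the hydroxyborate by iodine) normally proceeds with retention of alkene geometry and gives the halide needed for lithium exchange; exclusion of light and one equivalent of iodine should spare the ring diene.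

Step 4
Reactants: 8 (4R,6R)-4-hydroxy-2,2,6-trimethylcyclohexan-1-one
Product: 9 (4R,6R)-4-[(tert-butyldiphenylsilyl)oxy]-2,2,6-trimethylcyclohexan-1-one
Conditions: TBDPSCl, imidazole, DMF, rt
Reagents that add atoms: tert-butyl(chloro)diphenylsilane, CC(C)(C)[Si](Cl)(c1ccccc1)c1ccccc1
Why: Silyl ether formation on the unhindered secondary alcohol; the tert-butyldiphenylsilyl group is chosen because it should tolerate the acidic steps 8 and 10.

Step 5
Reactants: 9 (4R,6R)-4-[(tert-butyldiphenylsilyl)oxy]-2,2,6-trimethylcyclohexan-1-one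
Product: 11 (4R)-4-[(tert-butyldiphenylsilyl)oxy]-2,6,6-trimethylcyclohex-1-en-1-yl trifluoromethanesulfonate, via lithium enolate 10 (not isolated)
Conditions: LiN(i-Pr)2, THF, −78 to 0 °C; PhNTf2, 0 °C to rt
Reagents that add atoms: N-phenylbis(trifluoromethanesulfonimide), O=S(=O)(N(c1ccccc1)S(=O)(=O)C(F)(F)F)C(F)(F)F
Why: Enolate O-triflation; the ketone has a single enolisable α-carbon (the other is quaternary), so the enol triflate double bond can only form toward the methyl-bearing carbon, which erases the superfluous C6 stereocentre while the silyloxy carbon, γ to the carbonyl, is untouched.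

Step 6
Reactants: 11 (4R)-4-[(tert-butyldiphenylsilyl)oxy]-2,6,6-trimethylcyclohex-1-en-1-yl trifluoromethanesulfonate
Product: 12 methyl (4R)-4-[(tert-butyldiphenylsilyl)oxy]-2,6,6-trimethylcyclohex-1-ene-1-carboxylate
Conditions: Pd(OAc)2 (5 mol %), Ph2P(CH2)3PPh2, CO (1 atm), MeOH, Et3N, DMF, 70 °C
Reagents that add atoms: carbon monoxide, [C-]#[O+]; methanol, CO
Why: Palladium-catalysed alkoxycarbonylation of an enol triflate (oxidative addition, CO insertion, methanolysis) installs the one-carbon unit that becomes C7'.

Step 7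
Reactants: 12 methyl (4R)-4-[(tert-butyldiphenylsilyl)oxy]-2,6,6-trimethylcyclohex-1-ene-1-carboxylate
Product: 13 [(4R)-4-[(tert-butyldiphenylsilyl)oxy]-2,6,6-trimethylcyclohex-1-en-1-yl]methanol
Conditions: i-Bu2AlH (2.5 equiv), CH2Cl2, −78 to 0 °C; aqueous potassium sodium tartrate
Reagents that add atoms: none
Why: Hydride 1,2-reduction of the conjugated ester to the allylic alcohol; the silyl ether and the tetrasubstituted alkene are inert.

Step 8
Reactants: 13 [(4R)-4-[(tert-butyldiphenylsilyl)oxy]-2,6,6-trimethylcyclohex-1-en-1-yl]methanol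
Product: 14 {[(4R)-4-[(tert-butyldiphenylsilyl)oxy]-2,6,6-trimethylcyclohex-1-en-1-yl]methyl}(triphenyl)phosphonium bromide
Conditions: PPh3·HBr, CH2Cl2, rt
Reagents that add atoms: triphenylphosphine hydrobromide, [Br-].c1ccc(cc1)[PH+](c1ccccc1)c1ccccc1
Why: Allylic alcohol to phosphonium salt (ionisation to the allyl cation and capture by PPh3 at the primary terminus), the standard entry to cyclogeranyl Wittig salts; the silyl ether should be stable to the anhydrous salt.

Step 9
Reactants: 14 {[(4R)-4-[(tert-butyldiphenylsilyl)oxy]-2,6,6-trimethylcyclohex-1-en-1-yl]methyl}(triphenyl)phosphonium bromide; 15 crocetin dialdehyde, (2E,4E,6E,8E,10E,12E,14E)-2,6,11,15-tetramethylhexadeca-2,4,6,8,10,12,14-heptaenedial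
Product: 17 (2E,4E,6E,8E,10E,12E,14E,16E)-17-[(4R)-4-[(tert-butyldiphenylsilyl)oxy]-2,6,6-trimethylcyclohex-1-en-1-yl]-2,6,11,15-tetramethylheptadeca-2,4,6,8,10,12,14,16-octaenal, via phosphorus ylide 16 (not isolated)
Conditions: n-BuLi, THF, −78 to 0 °C; slow addition to 15 (3 equiv), THF/CH2Cl2, −78 °C to rt; dim light
Reagents that add atoms: none
Why: Wittig olefination; slow addition of the ylide to an excess of the symmetrical dialdehyde should favour mono-olefination (unreacted 15 is recovered), the E alkene is expected to dominate because the Z isomer clashes with the ring methyl groups, and this geometry is in any case inconsequential since the 7',8' bond becomes a single bond in step 10.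

Step 10
Reactants: 7 (6Z)-6-(iodomethylidene)-1,5,5-trimethylcyclohexa-1,3-diene; 17 the C30 silyloxy polyenal
Product: 20 (3'S)-3'-[(tert-butyldiphenylsilyl)oxy]-2,3,4',5'-tetradehydro-4,5'-retro-β,β-carotene (6Z,6'E, all-trans chain), via ring-A vinyllithium 18 (not isolated), via C40 carbinol 19 (not isolated)
Conditions: 7 (1.25 equiv), t-BuLi (2.5 equiv), Et2O, −78 °C; 17 in THF, −78 °C; sat. NH4Cl; crude 19, p-TsOH·H2O (5 mol %), CH2Cl2, −20 °C, 15 min, then Et3N; if needed I2 (1 mol %), hexane, diffuse light; argon, dim light throughout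
Reagents that add atoms: none
Why: Iodine–lithium exchange gives the vinyllithium with retention, which adds 1,2 to the polyenal, and the doubly allylic carbinol then ionises under acid to a cation delocalised from ring A to C5' and loses H-4', the one proton whose loss leaves the whole chromophore linearly conjugated (E1 retro-dehydration of a polyenyl carbinol, as in the formation of anhydroretinol); all chain bonds have partial double-bond character in the cation, so the all-trans chain and the exocyclic 6,7 and 6',7' geometries should be the thermodynamically preferred ones, the carbinol stereocentre disappears, and C3' is untouched, its descriptor changing from R to S only because the ring double bond moves next to it.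

Step 11
Reactants: 20 the silyl ether of the target
Product: 21 anhydroeschscholtzxanthin (CNP0202479.1), (3'S)-2,3,4',5'-tetradehydro-4,5'-retro-β,β-caroten-3'-ol
Conditions: Bu4NF, AcOH (1 equiv), THF, 0 °C to rt, dark
Reagents that add atoms: none
Why: Fluoride-induced cleavage of the silyl ether under essentially neutral conditions should leave the acid-sensitive allylic alcohol and the retro-polyene intact; no stereocentre is involved.

**Compound list**

1 | 3-methylbuta-1,2-diene | CC(C)=C=C | starting material
2 | (3-methylbuta-1,2-dien-1-yl)lithium | [Li]C=C=C(C)C | intermediate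
3 | 4,4,5,5-tetramethyl-2-(3-methylbuta-1,2-dien-1-yl)-1,3,2-dioxaborolane | CC(C)=C=CB1OC(C)(C)C(C)(C)O1 | intermediate
4 | 6-methyl-2H-pyran-2-one | CC1=CC=CC(=O)O1 | starting material
5 | rac-(6E)-1,5,5-trimethyl-6-[(4,4,5,5-tetramethyl-1,3,2-dioxaborolan-2-yl)methylidene]-2-oxabicyclo[2.2.2]oct-7-en-3-one (boron cis to the CMe2 carbon) | CC12OC(=O)C(C=C1)C(C)(C)\C2=C/B1OC(C)(C)C(C)(C)O1 | intermediate
6 | 4,4,5,5-tetramethyl-2-[(Z)-(2,6,6-trimethylcyclohexa-2,4-dien-1-ylidene)methyl]-1,3,2-dioxaborolane (boron cis to the CMe2 carbon) | CC1=CC=CC(C)(C)\C1=C/B1OC(C)(C)C(C)(C)O1 | intermediate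
7 | (6Z)-6-(iodomethylidene)-1,5,5-trimethylcyclohexa-1,3-diene | CC1=CC=CC(C)(C)\C1=C/I | intermediate
8 | (4R,6R)-4-hydroxy-2,2,6-trimethylcyclohexan-1-one | O=C1[C@H](C)C[C@@H](O)CC1(C)C | starting material
9 | (4R,6R)-4-[(tert-butyldiphenylsilyl)oxy]-2,2,6-trimethylcyclohexan-1-one | O=C1[C@H](C)C[C@@H](O[Si](c2ccccc2)(c2ccccc2)C(C)(C)C)CC1(C)C | intermediate
10 | lithium (4R)-4-[(tert-butyldiphenylsilyl)oxy]-2,6,6-trimethylcyclohex-1-en-1-olate | [Li+].[O-]C1=C(C)C[C@@H](O[Si](c2ccccc2)(c2ccccc2)C(C)(C)C)CC1(C)C | intermediate
11 | (4R)-4-[(tert-butyldiphenylsilyl)oxy]-2,6,6-trimethylcyclohex-1-en-1-yl trifluoromethanesulfonate | FC(F)(F)S(=O)(=O)OC1=C(C)C[C@@H](O[Si](c2ccccc2)(c2ccccc2)C(C)(C)C)CC1(C)C | intermediate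
12 | methyl (4R)-4-[(tert-butyldiphenylsilyl)oxy]-2,6,6-trimethylcyclohex-1-ene-1-carboxylate | COC(=O)C1=C(C)C[C@@H](O[Si](c2ccccc2)(c2ccccc2)C(C)(C)C)CC1(C)C | intermediate
13 | [(4R)-4-[(tert-butyldiphenylsilyl)oxy]-2,6,6-trimethylcyclohex-1-en-1-yl]methanol | OCC1=C(C)C[C@@H](O[Si](c2ccccc2)(c2ccccc2)C(C)(C)C)CC1(C)C | intermediate
14 | {[(4R)-4-[(tert-butyldiphenylsilyl)oxy]-2,6,6-trimethylcyclohex-1-en-1-yl]methyl}(triphenyl)phosphonium bromide | c1ccccc1[P+](c1ccccc1)(c1ccccc1)CC1=C(C)C[C@@H](O[Si](c2ccccc2)(c2ccccc2)C(C)(C)C)CC1(C)C.[Br-] | intermediate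
15 | crocetin dialdehyde, (2E,4E,6E,8E,10E,12E,14E)-2,6,11,15-tetramethylhexadeca-2,4,6,8,10,12,14-heptaenedial | O=C/C(C)=C/C=C/C(C)=C/C=C/C=C(C)/C=C/C=C(C)/C=O | starting material
16 | {[(4R)-4-[(tert-butyldiphenylsilyl)oxy]-2,6,6-trimethylcyclohex-1-en-1-yl]methylidene}(triphenyl)-λ5-phosphane | c1ccccc1P(c1ccccc1)(c1ccccc1)=CC1=C(C)C[C@@H](O[Si](c2ccccc2)(c2ccccc2)C(C)(C)C)CC1(C)C | intermediate
17 | (2E,4E,6E,8E,10E,12E,14E,16E)-17-[(4R)-4-[(tert-butyldiphenylsilyl)oxy]-2,6,6-trimethylcyclohex-1-en-1-yl]-2,6,11,15-tetramethylheptadeca-2,4,6,8,10,12,14,16-octaenal | O=C/C(C)=C/C=C/C(C)=C/C=C/C=C(C)/C=C/C=C(C)/C=C/C1=C(C)C[C@@H](O[Si](c2ccccc2)(c2ccccc2)C(C)(C)C)CC1(C)C | intermediate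
18 | [(Z)-(2,6,6-trimethylcyclohexa-2,4-dien-1-ylidene)methyl]lithium | CC1=CC=CC(C)(C)\C1=C/[Li] | intermediate
19 | (3E,5E,7E,9E,11E,13E,15E,17E)-18-[(4R)-4-[(tert-butyldiphenylsilyl)oxy]-2,6,6-trimethylcyclohex-1-en-1-yl]-3,7,12,16-tetramethyl-1-[(1Z)-2,6,6-trimethylcyclohexa-2,4-dien-1-ylidene]octadeca-3,5,7,9,11,13,15,17-octaen-2-ol (both epimers at the carbinol carbon) | CC1=CC=CC(C)(C)\C1=C/C(O)/C(C)=C/C=C/C(C)=C/C=C/C=C(C)/C=C/C=C(C)/C=C/C1=C(C)C[C@@H](O[Si](c2ccccc2)(c2ccccc2)C(C)(C)C)CC1(C)C | intermediate
20 | (3'S)-3'-[(tert-butyldiphenylsilyl)oxy]-2,3,4',5'-tetradehydro-4,5'-retro-β,β-carotene (6Z,6'E, all-trans chain; each side chain cis to the CMe2 carbon of its ring) | CC1=CC=CC(C)(C)\C1=C/C=C(C)/C=C/C=C(C)/C=C/C=C/C(C)=C/C=C/C(C)=C/C=C1/C(C)=C[C@@H](O[Si](c2ccccc2)(c2ccccc2)C(C)(C)C)CC1(C)C | intermediate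
21 | anhydroeschscholtzxanthin (CNP0202479.1), (3'S)-2,3,4',5'-tetradehydro-4,5'-retro-β,β-caroten-3'-ol (6Z,6'E, all-trans chain) | CC1=CC=CC(C)(C)\C1=C/C=C(C)/C=C/C=C(C)/C=C/C=C/C(C)=C/C=C/C(C)=C/C=C1/C(C)=C[C@@H](O)CC1(C)C | target

**Step count and risks**

Total steps: 11. Longest linear sequence: 8 steps (8 to 21, steps 4–11); the ring-A branch has 3 steps before the union.

Steps most likely to fail:

1. Step 2 (proposed new method). The cycloaddition may occur at the boron-bearing π bond of the allene, or thermal self-reaction of the allene may outpace the cycloaddition. The fallback sets out from pyrone 4 and returns at boronate 6, using known chemistry that still closes ring A through the same two bonds. Pyrone 4 is heated, or pressurised at 10–15 kbar in CH2Cl2, with 3-methylbut-2-enal (CC(C)=CC=O) in a normal-demand Diels–Alder reaction of a 2-pyrone with a conjugated carbonyl alkene. The bridged lactone 1,5,5-trimethyl-3-oxo-2-oxabicyclo[2.2.2]oct-7-ene-6-carbaldehyde F1 should lose CO2 on warming to give 2,6,6-trimethylcyclohexa-2,4-diene-1-carbaldehyde F2. Deprotonation with KN(SiMe3)2 should give potassium (2,6,6-trimethylcyclohexa-2,4-dien-1-ylidene)methanolate F3, and O-triflation with PhNTf2 should give (2,6,6-trimethylcyclohexa-2,4-dien-1-ylidene)methyl trifluoromethanesulfonate F4. Miyaura borylation (PdCl2(PPh3)2, PPh3, KOPh, bis(pinacolato)diboron, toluene, 50 °C) then gives 6. A mixture of exocyclic alkene isomers would be tolerable because this geometry can equilibrate at the cation stage of step 10.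

2. Step 10. The delocalised cation may lose a proton from a chain methyl group (cross-conjugated isomers) instead of C4', or the allylic silyl ether of the product may ionise under the acid and dehydrate a second time. The fallback sets out from 7 and 17 and returns at 20. The same vinyllithium addition is run, but the lithium alkoxide is capped in the flask with methyl chloroformate to give the allylic methyl carbonate of carbinol 19, F5. This is eliminated without Brønsted acid by catalytic Pd(PPh3)4 in THF at rt (zerovalent palladium ionises the carbonate with loss of CO2 to a polyenyl complex of divalent palladium, which undergoes β-hydride loss; Tsuji-type diene synthesis). A trace of I2 in diffuse light then equilibrates the geometric isomers.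

3. Step 3. The alkene geometry may be lost, or the ring diene iodinated, during iododeboronation, and the trienyl iodide may decompose in light. The fallback sets out from boronate 6 and returns at carbinol 19. The iodide and the organolithium are left out, and 6 is added directly to aldehyde 17 by 1,2-addition of the alkenylboron reagent under catalysis by monovalent rhodium ([Rh(OH)(cod)]2, P(t-Bu)3, dioxane/H2O, 50 °C), the bulky phosphine being expected to favour carbonyl over conjugate addition. The crude carbinol is then dehydrated as in step 10. This fallback makes no new compound (F0).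

Further compounds
F1 | step 2 | 1,5,5-trimethyl-3-oxo-2-oxabicyclo[2.2.2]oct-7-ene-6-carbaldehyde | CC12OC(=O)C(C=C1)C(C)(C)C2C=O
F2 | step 2 | 2,6,6-trimethylcyclohexa-2,4-diene-1-carbaldehyde | CC1=CC=CC(C)(C)C1C=O
F3 | step 2 | potassium (2,6,6-trimethylcyclohexa-2,4-dien-1-ylidene)methanolate | CC1=CC=CC(C)(C)C1=C[O-].[K+]
F4 | step 2 | (2,6,6-trimethylcyclohexa-2,4-dien-1-ylidene)methyl trifluoromethanesulfonate | CC1=CC=CC(C)(C)C1=COS(=O)(=O)C(F)(F)F
F5 | step 10 | methyl carbonate of carbinol 19 | CC1=CC=CC(C)(C)\C1=C/C(OC(=O)OC)/C(C)=C/C=C/C(C)=C/C=C/C=C(C)/C=C/C=C(C)/C=C/C1=C(C)C[C@@H](O[Si](c2ccccc2)(c2ccccc2)C(C)(C)C)CC1(C)C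
F0 | step 3 | none | none
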